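**Retrosynthetic overview** (ring A = benzene ring C4a–C8a; ring B = pyranone ring O1, C2, C3, C4, C4a, C8a)

1. Target ⇒ C4 ketone released from a spiro-1,3-dithiane and two MOM ethers removed last; every basic or organometallic step runs on the dithioketal, where C3 cannot epimerise and ring B cannot open.
2. C8 side chain ⇒ Negishi coupling of the C8 arylzinc with an (E)-β-triflyloxy hexenoate, then CuH reduction for the benzylic centre; C6 prenyl ⇒ lithiation between the two MOM ethers.
3. Ring B ⇒ C4–C3 bond: the lithiated 2-aryl-1,3-dithiane carbon (C4) displaces a C3 tosylate with inversion. The feature used is the cis C2/C3 methyl pair of ring B, which is (2R,3R)-butane-2,3-diol with the O1–C2 bond kept and C3 inverted.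
4. Cyclisation precursor ⇒ 5-fluororesorcinol by formylation, MOM protection, SNAr by the diol alkoxide (retention at C2), dithioacetalisation and tosylation.
5. Ring order: ring A is bought; ring B is the only ring made (step 6).

Key step: step 6

Assumption: with the (E)-enoate, the (R)-configured biaryl bisphosphine is taken to deliver hydride to the face that gives the (R) benzylic centre, by analogy with simple (E)-β-aryl-β-alkyl enoates; the sense is to be confirmed on the first run and the (S)-ligand used if it is reversed.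

**Route**

Step 1
Reactants: 1 5-fluororesorcinol
Product: 2 2-fluoro-4,6-dihydroxybenzaldehyde
Conditions: POCl3, DMF, MeCN, 0 °C to rt; then H2O, 50 °C
Reagents that add atoms: N,N-dimethylformamide CN(C)C=O; water O
Why: Vilsmeier–Haack formylation of the electron-rich resorcinol should occur at C4, ortho to one hydroxyl and para to the other, in preference to the doubly flanked C2, as is usual for 5-substituted resorcinols.

Step 2
Reactants: 2 2-fluoro-4,6-dihydroxybenzaldehyde
Product: 3 2-fluoro-4,6-bis(methoxymethoxy)benzaldehyde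
Conditions: NaH, MOMCl, DMF, 0 °C to rt
Reagents that add atoms: chloromethyl methyl ether COCCl
Why: Williamson-type O-alkylation of the bis-phenoxide protects both hydroxyls, NaH being needed to engage the hydroxyl that is hydrogen-bonded to the formyl group.

Step 3
Reactants: 3 2-fluoro-4,6-bis(methoxymethoxy)benzaldehyde; 4 (2R,3R)-butane-2,3-diol
Product: 5 2-{[(2R,3R)-3-hydroxybutan-2-yl]oxy}-4,6-bis(methoxymethoxy)benzaldehyde
Conditions: 4 (4 equiv), NaH (1.2 equiv), DMF, 0 °C; then 3, 50 °C
Reagents that add atoms: none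
Why: Nucleophilic aromatic substitution (addition–elimination) of the fluoride ortho to the formyl group by the monosodium alkoxide of the C2-symmetric diol forms the aryl ether without breaking either carbinol C–O bond, so both centres stay (R), and the excess of diol suppresses double arylation.

Step 4
Reactants: 5 2-{[(2R,3R)-3-hydroxybutan-2-yl]oxy}-4,6-bis(methoxymethoxy)benzaldehyde; 6 propane-1,3-dithiol
Product: 7 (2R,3R)-3-[2-(1,3-dithian-2-yl)-3,5-bis(methoxymethoxy)phenoxy]butan-2-ol
Conditions: 6 (1.1 equiv), BF3·OEt2 (0.3 equiv), CH2Cl2, −40 °C; Et3N quench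
Reagents that add atoms: none
Why: Lewis-acid-catalysed dithioacetalisation is fast for the easily ionised trialkoxybenzaldehyde, so a sub-stoichiometric amount of BF3·OEt2 at low temperature should convert the formyl group while sparing the aryl MOM acetals.

Step 5
Reactants: 7 (2R,3R)-3-[2-(1,3-dithian-2-yl)-3,5-bis(methoxymethoxy)phenoxy]butan-2-ol
Product: 8 (2R,3R)-3-[2-(1,3-dithian-2-yl)-3,5-bis(methoxymethoxy)phenoxy]butan-2-yl 4-methylbenzenesulfonate
Conditions: TsCl, Et3N, DMAP (cat.), CH2Cl2, 0 °C to rt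
Reagents that add atoms: 4-methylbenzenesulfonyl chloride Cc1ccc(cc1)S(Cl)(=O)=O
Why: Sulfonylation of the secondary alcohol forms only the O–S bond, so the carbinol carbon keeps its (R) configuration and gains a non-enolisable leaving group that tolerates a lithium amide base.

Step 6
Reactants: 8 (2R,3R)-3-[2-(1,3-dithian-2-yl)-3,5-bis(methoxymethoxy)phenoxy]butan-2-yl 4-methylbenzenesulfonate
Product: 10 (2R,3S)-5,7-bis(methoxymethoxy)-2,3-dimethylspiro[chromane-4,2'-[1,3]dithiane], via 2-lithiodithiane tosylate 9 (not isolated)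
Conditions: LiN(i-Pr)2 (LDA, 1.3 equiv), THF/DMPU, −78 °C to −10 °C
Reagents that add atoms: none
Why: LDA removes the benzylic C–H flanked by two sulfur atoms, the most acidic site of 8, to give 9, whose carbanion carbon (future C4) attacks C3 from the side opposite the tosylate. The closest known reaction type is the Corey–Seebach alkylation of 2-lithio-1,3-dithianes with sulfonate esters, which inverts secondary carbon cleanly and is known intramolecularly in the closure of dithianes carrying a remote leaving group to cycloalkanone dithioketals. Ring B is closed in the 6-exo-tet mode through the new C4–C3 bond, its members being C4, C4a, C8a, O1, C2 and C3. The new C3 stereocentre is set by the substrate alone: the (R) carbinol carbon is inverted to (S), while C2, whose C–O bond is never broken, stays (R), so the two methyl groups end up cis. The step needs substitution to outrun E2 loss of the sulfonate towards an enol or allyl ether, and this is favoured by the tether, by the soft and weakly basic dithianyl anion, by a sulfonate (not a halide) leaving group that does not invite electron transfer, and by the low temperature. Deprotonation on ring A between the MOM ethers and attack at the sulfonate sulfur, both expected with butyllithium, are avoided by the weaker, hindered amide base.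

Step 7
Reactants: 10 (2R,3S)-5,7-bis(methoxymethoxy)-2,3-dimethylspiro[chromane-4,2'-[1,3]dithiane]
Product: 12 (2R,3S)-5,7-bis(methoxymethoxy)-2,3-dimethyl-6-(3-methylbut-2-en-1-yl)spiro[chromane-4,2'-[1,3]dithiane], via C6 aryllithium 11 (not isolated)
Conditions: n-BuLi, THF, 0 °C; then CuBr·SMe2 (10 mol %), prenyl bromide, −78 °C to rt
Reagents that add atoms: 1-bromo-3-methylbut-2-ene CC(C)=CCBr
Why: Directed ortho-metalation should occur at C6, between two chelating MOM ethers, in preference to C8, and the aryllithium is then allylated at the primary carbon of prenyl bromide under catalysis by monovalent copper (SN2 allylic substitution), the dithioketal being inert to butyllithium at this temperature.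

Step 8
Reactants: 13 methyl 3-oxohexanoate
Product: 14 methyl (2E)-3-{[(trifluoromethyl)sulfonyl]oxy}hex-2-enoate
Conditions: Me4NOH (25 % aq), Tf2O, hexanes, 5 °C
Reagents that add atoms: trifluoromethanesulfonic anhydride O=S(=O)(OS(=O)(=O)C(F)(F)F)C(F)(F)F
Why: O-Triflation of the β-keto ester enolate with a non-chelating tetramethylammonium counter-ion in a two-phase medium is known to favour the (E)-enol triflate, which fixes the alkene geometry carried into the coupling.

Step 9
Reactants: 12 (2R,3S)-5,7-bis(methoxymethoxy)-2,3-dimethyl-6-(3-methylbut-2-en-1-yl)spiro[chromane-4,2'-[1,3]dithiane]; 14 methyl (2E)-3-{[(trifluoromethyl)sulfonyl]oxy}hex-2-enoate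
Product: 17 methyl (2E)-3-[(2R,3S)-5,7-bis(methoxymethoxy)-2,3-dimethyl-6-(3-methylbut-2-en-1-yl)spiro[chromane-4,2'-[1,3]dithian]-8-yl]hex-2-enoate, via C8 aryllithium 15 (not isolated), via C8 arylzinc chloride 16 (not isolated)
Conditions: n-BuLi, TMEDA, THF, −20 °C; ZnCl2, −20 °C to rt; then 14, Pd2(dba)3 (2.5 mol %), SPhos (10 mol %), THF, 50 °C
Reagents that add atoms: none
Why: A second directed ortho-metalation at C8, the only ring hydrogen left and flanked by the C7 MOM ether and O1, followed by lithium-to-zinc exchange and Negishi cross-coupling under a bulky biarylphosphine, should form the hindered C8–C bond with retention of the (E) geometry, ring deprotonation being expected to be faster than lateral deprotonation of the prenyl methylene as in related MOM-protected prenylarenes.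

Step 10
Reactants: 17 methyl (2E)-3-[(2R,3S)-5,7-bis(methoxymethoxy)-2,3-dimethyl-6-(3-methylbut-2-en-1-yl)spiro[chromane-4,2'-[1,3]dithian]-8-yl]hex-2-enoate
Product: 18 methyl (3R)-3-[(2R,3S)-5,7-bis(methoxymethoxy)-2,3-dimethyl-6-(3-methylbut-2-en-1-yl)spiro[chromane-4,2'-[1,3]dithian]-8-yl]hexanoate
Conditions: Cu(OAc)2·H2O (5 mol %), (R)-DTBM-SEGPHOS (5 mol %), (EtO)2MeSiH, t-BuOH, toluene, 0 °C to rt
Reagents that add atoms: none
Why: Copper hydride catalysed asymmetric conjugate reduction (1,4-hydrosilylation) of the β,β-disubstituted enoate delivers hydride to one face of the (E)-alkene under control of the chiral bisphosphine, setting the (R) benzylic centre, while the prenyl alkene, the ester carbonyl and the dithioketal are not reduced.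

Step 11
Reactants: 18 methyl (3R)-3-[(2R,3S)-5,7-bis(methoxymethoxy)-2,3-dimethyl-6-(3-methylbut-2-en-1-yl)spiro[chromane-4,2'-[1,3]dithian]-8-yl]hexanoate
Product: 19 methyl (3R)-3-[(2R,3S)-5,7-bis(methoxymethoxy)-2,3-dimethyl-6-(3-methylbut-2-en-1-yl)-4-oxochroman-8-yl]hexanoate
Conditions: MeI, CaCO3, MeCN/H2O (9:1), 45 °C
Reagents that add atoms: water O
Why: Alkylative dithioketal hydrolysis (S-methylation, ionisation to the aryl-stabilised thionium ion and capture by water) under CaCO3 buffering unmasks the C4 ketone without acid or base, so the prenyl alkene, the MOM ethers and the C3 centre should be untouched.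

Step 12
Reactants: 19 methyl (3R)-3-[(2R,3S)-5,7-bis(methoxymethoxy)-2,3-dimethyl-6-(3-methylbut-2-en-1-yl)-4-oxochroman-8-yl]hexanoate
Product: 20 methyl (3R)-3-[(2R,3S)-5,7-dihydroxy-2,3-dimethyl-6-(3-methylbut-2-en-1-yl)-4-oxochroman-8-yl]hexanoate (CNP0068017.1)
Conditions: ZnBr2, n-PrSH, CH2Cl2, 0 °C to rt
Reagents that add atoms: none
Why: Lewis-acid-assisted acetal exchange of the two aryl MOM ethers with propanethiol (ZnBr2-promoted MOM cleavage) is fast at 0 °C and avoids both base, which would epimerise C3 or open ring B, and strong protic acid, which would cyclise the prenyl group onto the neighbouring phenols.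

**Compound list**

1 | 5-fluororesorcinol | Oc1cc(O)cc(F)c1 | starting material
2 | 2-fluoro-4,6-dihydroxybenzaldehyde | O=Cc1c(F)cc(O)cc1O | intermediate
3 | 2-fluoro-4,6-bis(methoxymethoxy)benzaldehyde | COCOc1cc(F)c(C=O)c(OCOC)c1 | intermediate
4 | (2R,3R)-butane-2,3-diol | C[C@@H](O)[C@@H](C)O | starting material
5 | 2-{[(2R,3R)-3-hydroxybutan-2-yl]oxy}-4,6-bis(methoxymethoxy)benzaldehyde | COCOc1cc(OCOC)c(C=O)c(O[C@H](C)[C@@H](C)O)c1 | intermediate
6 | propane-1,3-dithiol | SCCCS | starting material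
7 | (2R,3R)-3-[2-(1,3-dithian-2-yl)-3,5-bis(methoxymethoxy)phenoxy]butan-2-ol | COCOc1cc(OCOC)c(C2SCCCS2)c(O[C@H](C)[C@@H](C)O)c1 | intermediate
8 | (2R,3R)-3-[2-(1,3-dithian-2-yl)-3,5-bis(methoxymethoxy)phenoxy]butan-2-yl 4-methylbenzenesulfonate | COCOc1cc(OCOC)c(C2SCCCS2)c(O[C@H](C)[C@@H](C)OS(=O)(=O)c2ccc(C)cc2)c1 | intermediate
9 | (2R,3R)-3-[2-(2-lithio-1,3-dithian-2-yl)-3,5-bis(methoxymethoxy)phenoxy]butan-2-yl 4-methylbenzenesulfonate | COCOc1cc(OCOC)c(C2([Li])SCCCS2)c(O[C@H](C)[C@@H](C)OS(=O)(=O)c2ccc(C)cc2)c1 | intermediate (not isolated)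
10 | (2R,3S)-5,7-bis(methoxymethoxy)-2,3-dimethylspiro[chromane-4,2'-[1,3]dithiane] | COCOc1cc(OCOC)c2c(c1)O[C@H](C)[C@H](C)C21SCCCS1 | intermediate
11 | 6-lithio derivative of 10 | COCOc1c([Li])c(OCOC)c2c(c1)O[C@H](C)[C@H](C)C21SCCCS1 | intermediate (not isolated)
12 | (2R,3S)-5,7-bis(methoxymethoxy)-2,3-dimethyl-6-(3-methylbut-2-en-1-yl)spiro[chromane-4,2'-[1,3]dithiane] | COCOc1c(CC=C(C)C)c(OCOC)c2c(c1)O[C@H](C)[C@H](C)C21SCCCS1 | intermediate
13 | methyl 3-oxohexanoate | CCCC(=O)CC(=O)OC | starting material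
14 | methyl (2E)-3-{[(trifluoromethyl)sulfonyl]oxy}hex-2-enoate | CCC/C(OS(=O)(=O)C(F)(F)F)=C\C(=O)OC | intermediate
15 | 8-lithio derivative of 12 | COCOc1c(CC=C(C)C)c(OCOC)c2c(c1[Li])O[C@H](C)[C@H](C)C21SCCCS1 | intermediate (not isolated)
16 | 8-(chlorozincio) derivative of 12 | COCOc1c(CC=C(C)C)c(OCOC)c2c(c1[Zn]Cl)O[C@H](C)[C@H](C)C21SCCCS1 | intermediate (not isolated)
17 | methyl (2E)-3-[(2R,3S)-5,7-bis(methoxymethoxy)-2,3-dimethyl-6-(3-methylbut-2-en-1-yl)spiro[chromane-4,2'-[1,3]dithian]-8-yl]hex-2-enoate | CCC/C(=C\C(=O)OC)c1c(OCOC)c(CC=C(C)C)c(OCOC)c2c1O[C@H](C)[C@H](C)C21SCCCS1 | intermediate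
18 | methyl (3R)-3-[(2R,3S)-5,7-bis(methoxymethoxy)-2,3-dimethyl-6-(3-methylbut-2-en-1-yl)spiro[chromane-4,2'-[1,3]dithian]-8-yl]hexanoate | CCC[C@H](CC(=O)OC)c1c(OCOC)c(CC=C(C)C)c(OCOC)c2c1O[C@H](C)[C@H](C)C21SCCCS1 | intermediate
19 | methyl (3R)-3-[(2R,3S)-5,7-bis(methoxymethoxy)-2,3-dimethyl-6-(3-methylbut-2-en-1-yl)-4-oxochroman-8-yl]hexanoate | CCC[C@H](CC(=O)OC)c1c(OCOC)c(CC=C(C)C)c(OCOC)c2c1O[C@H](C)[C@H](C)C2=O | intermediate
20 | methyl (3R)-3-[(2R,3S)-5,7-dihydroxy-2,3-dimethyl-6-(3-methylbut-2-en-1-yl)-4-oxochroman-8-yl]hexanoate | CCC[C@H](CC(=O)OC)c1c(O)c(CC=C(C)C)c(O)c2c1O[C@H](C)[C@H](C)C2=O | target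

**Step count**

Total: 12 steps. Longest linear sequence: 11 steps (steps 1 to 7 and 9 to 12); step 8 is a one-step side branch.

**Steps most likely to fail**

Risk 1, step 6. Elimination of the sulfonate (E2, by the dithianyl anion or the amide base) may outrun substitution at the hindered secondary carbon, or deprotonation of the crowded dithiane C–H may stay incomplete. The fallback forms C3–C4 intermolecularly and closes ring B at O1–C8a instead. It sets out from 3: dithioacetalisation with 6 as in step 4 would give 2-[2-fluoro-4,6-bis(methoxymethoxy)phenyl]-1,3-dithiane F1. Its lithio derivative (n-BuLi, THF, −78 °C) would open commercial (2R,3R)-2,3-dimethyloxirane (C[C@H]1O[C@@H]1C) under BF3·OEt2 activation at −78 °C, with inversion at the attacked carbon, to give (2R,3S)-3-{2-[2-fluoro-4,6-bis(methoxymethoxy)phenyl]-1,3-dithian-2-yl}butan-2-ol F2. The potassium alkoxide of F2 (KN(SiMe3)2, THF/DMPU, 80 °C) would then displace the fluoride, which sits meta to both alkoxy groups and is therefore not deactivated by resonance, in an intramolecular SNAr with retention at C2. This comes back to the route at 10.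

Risk 2, step 9. Lateral deprotonation at the allylic and benzylic methylene of the prenyl group may compete with ring metalation at C8, and transmetalation or coupling of the doubly ortho-substituted arylzinc may be slow. The fallback carries C6 as a silyl group and brings in the prenyl group by cross-coupling after the ketone is unmasked. It sets out from 10: C6 lithiation as in step 7 with Me3SiCl quench would give (2R,3S)-5,7-bis(methoxymethoxy)-2,3-dimethyl-6-(trimethylsilyl)spiro[chromane-4,2'-[1,3]dithiane] F3, which has no acidic benzylic C–H. The metalation and Negishi sequence of step 9 with 14 would give methyl (2E)-3-[(2R,3S)-5,7-bis(methoxymethoxy)-2,3-dimethyl-6-(trimethylsilyl)spiro[chromane-4,2'-[1,3]dithian]-8-yl]hex-2-enoate F4. The reduction of step 10 would give methyl (3R)-3-[(2R,3S)-5,7-bis(methoxymethoxy)-2,3-dimethyl-6-(trimethylsilyl)spiro[chromane-4,2'-[1,3]dithian]-8-yl]hexanoate F5, and the hydrolysis of step 11 would give methyl (3R)-3-[(2R,3S)-5,7-bis(methoxymethoxy)-2,3-dimethyl-4-oxo-6-(trimethylsilyl)chroman-8-yl]hexanoate F6. Ipso-iododesilylation (ICl, CH2Cl2, −78 °C) would give methyl (3R)-3-[(2R,3S)-6-iodo-5,7-bis(methoxymethoxy)-2,3-dimethyl-4-oxochroman-8-yl]hexanoate F7. A Stille coupling with tributyl(3-methylbut-2-en-1-yl)stannane under neutral conditions (Pd2(dba)3, AsPh3, DMF, 60 °C) would then give 19, where the route resumes at step 12.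

Risk 3, step 10. Hydride delivery to the twisted, doubly ortho-substituted aryl enoate may be sluggish or show poor facial selectivity, and the sense of induction is only assumed. The fallback sets the benzylic centre with a covalently bound auxiliary whose sense follows from a chelate model. It sets out from 12: C8 lithiation as in step 9 and quench with DMF would give (2R,3S)-5,7-bis(methoxymethoxy)-2,3-dimethyl-6-(3-methylbut-2-en-1-yl)spiro[chromane-4,2'-[1,3]dithiane]-8-carbaldehyde F8. Horner–Wadsworth–Emmons olefination with the known reagent diethyl {2-oxo-2-[(4R)-2-oxo-4-phenyl-1,3-oxazolidin-3-yl]ethyl}phosphonate (CCOP(=O)(CC(=O)N1[C@H](c2ccccc2)COC1=O)OCC; LiCl, i-Pr2NEt, MeCN) would give (4R)-3-{(2E)-3-[(2R,3S)-5,7-bis(methoxymethoxy)-2,3-dimethyl-6-(3-methylbut-2-en-1-yl)spiro[chromane-4,2'-[1,3]dithian]-8-yl]prop-2-enoyl}-4-phenyl-1,3-oxazolidin-2-one F9. Conjugate addition of n-PrMgBr with CuBr·SMe2 (THF/Me2S, −40 °C) should deliver propyl to the face opposite the phenyl group of the magnesium-chelated syn-s-cis imide and give (4R)-3-{(3R)-3-[(2R,3S)-5,7-bis(methoxymethoxy)-2,3-dimethyl-6-(3-methylbut-2-en-1-yl)spiro[chromane-4,2'-[1,3]dithian]-8-yl]hexanoyl}-4-phenyl-1,3-oxazolidin-2-one F10. Methanolysis with MeOMgBr (MeOH/THF, 0 °C) would release the methyl ester and come back to the route at 18.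

**Further compounds**

F1 | step 6 | 2-[2-fluoro-4,6-bis(methoxymethoxy)phenyl]-1,3-dithiane | COCOc1cc(F)c(C2SCCCS2)c(OCOC)c1
F2 | step 6 | (2R,3S)-3-{2-[2-fluoro-4,6-bis(methoxymethoxy)phenyl]-1,3-dithian-2-yl}butan-2-ol | COCOc1cc(F)c(c(OCOC)c1)C1(SCCCS1)[C@@H](C)[C@@H](C)O
F3 | step 9 | (2R,3S)-5,7-bis(methoxymethoxy)-2,3-dimethyl-6-(trimethylsilyl)spiro[chromane-4,2'-[1,3]dithiane] | COCOc1c([Si](C)(C)C)c(OCOC)c2c(c1)O[C@H](C)[C@H](C)C21SCCCS1
F4 | step 9 | methyl (2E)-3-[(2R,3S)-5,7-bis(methoxymethoxy)-2,3-dimethyl-6-(trimethylsilyl)spiro[chromane-4,2'-[1,3]dithian]-8-yl]hex-2-enoate | CCC/C(=C\C(=O)OC)c1c(OCOC)c([Si](C)(C)C)c(OCOC)c2c1O[C@H](C)[C@H](C)C21SCCCS1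
F5 | step 9 | methyl (3R)-3-[(2R,3S)-5,7-bis(methoxymethoxy)-2,3-dimethyl-6-(trimethylsilyl)spiro[chromane-4,2'-[1,3]dithian]-8-yl]hexanoate | CCC[C@H](CC(=O)OC)c1c(OCOC)c([Si](C)(C)C)c(OCOC)c2c1O[C@H](C)[C@H](C)C21SCCCS1
F6 | step 9 | methyl (3R)-3-[(2R,3S)-5,7-bis(methoxymethoxy)-2,3-dimethyl-4-oxo-6-(trimethylsilyl)chroman-8-yl]hexanoate | CCC[C@H](CC(=O)OC)c1c(OCOC)c([Si](C)(C)C)c(OCOC)c2c1O[C@H](C)[C@H](C)C2=O
F7 | step 9 | methyl (3R)-3-[(2R,3S)-6-iodo-5,7-bis(methoxymethoxy)-2,3-dimethyl-4-oxochroman-8-yl]hexanoate | CCC[C@H](CC(=O)OC)c1c(OCOC)c(I)c(OCOC)c2c1O[C@H](C)[C@H](C)C2=O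
F8 | step 10 | (2R,3S)-5,7-bis(methoxymethoxy)-2,3-dimethyl-6-(3-methylbut-2-en-1-yl)spiro[chromane-4,2'-[1,3]dithiane]-8-carbaldehyde | COCOc1c(CC=C(C)C)c(OCOC)c2c(c1C=O)O[C@H](C)[C@H](C)C21SCCCS1
F9 | step 10 | (4R)-3-{(2E)-3-[(2R,3S)-5,7-bis(methoxymethoxy)-2,3-dimethyl-6-(3-methylbut-2-en-1-yl)spiro[chromane-4,2'-[1,3]dithian]-8-yl]prop-2-enoyl}-4-phenyl-1,3-oxazolidin-2-one | O=C(/C=C/c1c(OCOC)c(CC=C(C)C)c(OCOC)c2c1O[C@H](C)[C@H](C)C21SCCCS1)N1[C@H](c3ccccc3)COC1=O
F10 | step 10 | (4R)-3-{(3R)-3-[(2R,3S)-5,7-bis(methoxymethoxy)-2,3-dimethyl-6-(3-methylbut-2-en-1-yl)spiro[chromane-4,2'-[1,3]dithian]-8-yl]hexanoyl}-4-phenyl-1,3-oxazolidin-2-one | CCC[C@H](CC(=O)N1[C@H](c2ccccc2)COC1=O)c1c(OCOC)c(CC=C(C)C)c(OCOC)c2c1O[C@H](C)[C@H](C)C21SCCCS1
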